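**Retrosynthetic overview**
- The dihydrofuran enol ether is unveiled last by dehydrating a C15 lactol; C15 is carried until then as a methyl acetal that comes in with the aldol partner.
- The 7-ketone and 8β-acetate come from a 7β,8β-diol; the C9–O–C13 spiro ether and the 8β-oxygen arise together from a 7β-hydroxyl-directed β-epoxidation of a Δ8 alkene and 5-exo opening by the C13 hydroxyl.
- C13 (R) is set by Sharpless epoxidation and hydride opening of a (12E)-12-en-16-ol.
- Key C12–C13 bond: aldol addition of the lithium enolate of methyl 4,4-dimethoxybutanoate to a C12 aldehyde made from (+)-sclareolide, which supplies rings A and B with C5 and C10.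
- Ring order: decalin (chiral pool), then the methoxytetrahydrofuran (step 12), then the spiro tetrahydrofuran (step 14), then the dihydrofuran (step 18).

Assumption: names use labdane numbering (decalin C1–C10, side chain C11–C16, C17 = methyl on C8), α is the face opposite the C10 methyl, and compounds 16–23 are carried as C15 anomer mixtures (15ξ) that converge in step 18.

The target is (5S,8R,9S,10S,13R): 5α-H, 10β-CH3, 8β-OAc/8α-CH3, 9α-O/9β-C11.

**Step 1**
Reactants: 1 (+)-sclareolide
Product: 2 methyl 13,14,15,16-tetranorlabd-8-en-12-oate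
Conditions: conc. H2SO4, MeOH, reflux, 24 h
Reagents that add atoms: methanol, CO
Why: Acid-catalysed transesterification opens the lactone and E1 loss of the tertiary C8 oxygen under equilibrating conditions gives mainly the tetrasubstituted Δ8(9) alkene (minor Δ7 and Δ8(17) isomers are removed on AgNO3-impregnated silica and re-equilibrated), with C5 and C10 unchanged from the chiral pool.

**Step 2**
Reactants: 2 methyl 13,14,15,16-tetranorlabd-8-en-12-oate
Product: 3 methyl 7-oxo-13,14,15,16-tetranorlabd-8-en-12-oate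
Conditions: Na2CrO4, NaOAc, AcOH/Ac2O, 40 °C
Reagents that add atoms: sodium chromate, [Na+].[Na+].[O-][Cr](=O)(=O)[O-]
Why: Chromate allylic oxidation takes the ring methylene C7, because the other allylic CH2 (C11) is deactivated by the neighbouring ester, and gives the conjugated enone.

**Step 3**
Reactants: 3 methyl 7-oxo-13,14,15,16-tetranorlabd-8-en-12-oate
Product: 4 methyl 7β-hydroxy-13,14,15,16-tetranorlabd-8-en-12-oate (7S)
Conditions: NaBH4, CeCl3·7H2O, MeOH, −20 °C
Reagents that add atoms: none
Why: Luche 1,2-reduction delivers hydride along the axial α trajectory of the half-chair enone and gives the pseudo-equatorial 7β-alcohol without touching the ester, any 7α epimer being removed by chromatography.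

**Step 4**
Reactants: 4 methyl 7β-hydroxy-13,14,15,16-tetranorlabd-8-en-12-oate
Product: 5 methyl 7β-(tert-butyldimethylsilyloxy)-13,14,15,16-tetranorlabd-8-en-12-oate
Conditions: TBSOTf, 2,6-lutidine, CH2Cl2, −78 to 0 °C
Reagents that add atoms: tert-butyldimethylsilyl triflate, CC(C)(C)[Si](C)(C)OS(=O)(=O)C(F)(F)F
Why: Silylation with the reactive silyl triflate protects the hindered allylic alcohol so that it survives the enolate, hydride and titanium steps and cannot direct the later Sharpless epoxidation.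

**Step 5**
Reactants: 5 methyl 7β-(tert-butyldimethylsilyloxy)-13,14,15,16-tetranorlabd-8-en-12-oate
Product: 6 7β-(tert-butyldimethylsilyloxy)-13,14,15,16-tetranorlabd-8-en-12-ol
Conditions: iBu2AlH, CH2Cl2, −78 to 0 °C
Reagents that add atoms: none
Why: Hydride reduction of the ester to the primary alcohol is used in place of a partial reduction because it is the more dependable way to the sensitive aldehyde.

**Step 6**
Reactants: 6 7β-(tert-butyldimethylsilyloxy)-13,14,15,16-tetranorlabd-8-en-12-ol
Product: 7 7β-(tert-butyldimethylsilyloxy)-13,14,15,16-tetranorlabd-8-en-12-al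
Conditions: Dess–Martin periodinane, NaHCO3, CH2Cl2, 0 °C to rt
Reagents that add atoms: none
Why: Buffered Dess–Martin oxidation gives the β,γ-unsaturated aldehyde under neutral conditions without moving the tetrasubstituted double bond, and the aldehyde is used at once.

**Step 7**
Reactants: 7 7β-(tert-butyldimethylsilyloxy)-13,14,15,16-tetranorlabd-8-en-12-al, 8 methyl 4,4-dimethoxybutanoate
Product: 10 methyl 7β-(tert-butyldimethylsilyloxy)-12-hydroxy-15,15-dimethoxylabd-8-en-16-oate (mixture of C12/C13 diastereomers), via lithium enolate 9 (not isolated)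
Conditions: 8, LiN(iPr)2, THF, −78 °C; then 7, −78 °C; aq. NH4Cl
Reagents that add atoms: none
Why: Intermolecular aldol addition of the preformed lithium ester enolate to the unhindered aldehyde is faster at −78 °C than deprotonation at C11 and joins the decalin fragment to the C13–C16 fragment at C12–C13, the two new stereocentres being erased again in steps 8–11.

**Step 8**
Reactants: 10 methyl 7β-(tert-butyldimethylsilyloxy)-12-hydroxy-15,15-dimethoxylabd-8-en-16-oate
Product: 12 methyl (12E)-7β-(tert-butyldimethylsilyloxy)-15,15-dimethoxylabda-8,12-dien-16-oate, via C12 mesylate 11 (not isolated)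
Conditions: MsCl, Et3N, CH2Cl2, 0 °C; then DBU, 0 °C to rt
Reagents that add atoms: none
Why: Mesylation and E1cB elimination through the ester enolate give the thermodynamically preferred (E)-trisubstituted enoate (tiglate-type geometry) from both aldol diastereomers, with short contact with DBU to avoid deconjugation into the skipped diene.

**Step 9**
Reactants: 12 methyl (12E)-7β-(tert-butyldimethylsilyloxy)-15,15-dimethoxylabda-8,12-dien-16-oate
Product: 13 (12E)-7β-(tert-butyldimethylsilyloxy)-15,15-dimethoxylabda-8,12-dien-16-ol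
Conditions: iBu2AlH, CH2Cl2, −78 °C
Reagents that add atoms: none
Why: Clean 1,2-reduction of the enoate gives the trisubstituted allylic alcohol needed for the asymmetric epoxidation, with acetal and silyl ether untouched.

**Step 10**
Reactants: 13 (12E)-7β-(tert-butyldimethylsilyloxy)-15,15-dimethoxylabda-8,12-dien-16-ol
Product: 14 (12R,13R)-12,13-epoxy-7β-(tert-butyldimethylsilyloxy)-15,15-dimethoxylabd-8-en-16-ol
Conditions: Ti(OiPr)4 (10 mol %), D-(−)-diethyl tartrate (12 mol %), tBuOOH, 4 Å MS, CH2Cl2, −20 °C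
Reagents that add atoms: tert-butyl hydroperoxide, CC(C)(C)OO
Why: Sharpless asymmetric epoxidation with the D-(−)-tartrate ligand gives the (12R,13R)-epoxide under reagent control and so fixes C13, while the Δ8 alkene, which is not part of an allylic alcohol, does not react.

**Step 11**
Reactants: 14 (12R,13R)-12,13-epoxy-7β-(tert-butyldimethylsilyloxy)-15,15-dimethoxylabd-8-en-16-ol
Product: 15 (13R)-7β-(tert-butyldimethylsilyloxy)-15,15-dimethoxylabd-8-ene-13,16-diol
Conditions: LiAlH4, THF, 0 °C to rt
Reagents that add atoms: none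
Why: SN2 hydride opening of the 2,3-epoxy alcohol at the less substituted C12 removes the aldol oxygen and leaves the tertiary C13 carbinol with its configuration untouched (13R).

**Step 12**
Reactants: 15 (13R)-7β-(tert-butyldimethylsilyloxy)-15,15-dimethoxylabd-8-ene-13,16-diol
Product: 16 (13R)-7β-(tert-butyldimethylsilyloxy)-15ξ-methoxy-15,16-epoxylabd-8-en-13-ol
Conditions: PPTS (cat.), 4 Å MS, CH2Cl2, rt
Reagents that add atoms: none
Why: Acid-catalysed intramolecular transacetalisation closes the five-membered methyl furanoside from the primary C16 hydroxyl, which masks that hydroxyl and keeps C15 at the aldehyde level, while the tertiary C13 hydroxyl could only form a four-membered ring and stays free.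

**Step 13**
Reactants: 16 (13R)-7β-(tert-butyldimethylsilyloxy)-15ξ-methoxy-15,16-epoxylabd-8-en-13-ol
Product: 17 (13R)-15ξ-methoxy-15,16-epoxylabd-8-ene-7β,13-diol
Conditions: Bu4NF, THF, rt to 40 °C
Reagents that add atoms: none
Why: Fluoride desilylation frees the allylic 7β-hydroxyl that has to direct the epoxidation, under conditions that do not affect the acetal.

**Step 14**
Reactants: 17 (13R)-15ξ-methoxy-15,16-epoxylabd-8-ene-7β,13-diol
Product: 19 (13R)-9α,13:15,16-diepoxy-15ξ-methoxylabdane-7β,8β-diol, via 8β,9β-epoxide 18 (not isolated)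
Conditions: mCPBA, NaHCO3, CH2Cl2, 0 °C; then CSA (10 mol %), 0 °C to rt
Reagents that add atoms: 3-chloroperbenzoic acid, OOC(=O)c1cccc(Cl)c1
Why: In a Henbest hydroxyl-directed epoxidation the pseudo-equatorial 7β-OH hydrogen-bonds the peracid and delivers oxygen to the β face (as in 3β-hydroxy-Δ4-steroids), and acid then triggers 5-exo-tet opening at C9 by the C13 hydroxyl from the α face with inversion (trans-diaxial, Fürst–Plattner), which sets C9 (O α, C11 β) and C8 (β-OH, α-CH3) together.

**Step 15**
Reactants: 19 (13R)-9α,13:15,16-diepoxy-15ξ-methoxylabdane-7β,8β-diol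
Product: 20 (13R)-8β-hydroxy-9α,13:15,16-diepoxy-15ξ-methoxylabdan-7-one
Conditions: 2-iodoxybenzoic acid (IBX), DMSO, rt
Reagents that add atoms: none
Why: IBX oxidation converts only the secondary 7-hydroxyl of the cis-diol into the ketone without glycol cleavage, and the product cannot enolise toward C8, so the β-alkoxy ketone does not eliminate.

**Step 16**
Reactants: 20 (13R)-8β-hydroxy-9α,13:15,16-diepoxy-15ξ-methoxylabdan-7-one
Product: 21 (13R)-8β-acetoxy-9α,13:15,16-diepoxy-15ξ-methoxylabdan-7-one
Conditions: Ac2O, DMAP, Et3N, ClCH2CH2Cl, 50 °C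
Reagents that add atoms: acetic anhydride, CC(=O)OC(C)=O
Why: DMAP-catalysed (Steglich-type) acylation through the N-acetylpyridinium ion acetylates the hindered axial tertiary α-ketol hydroxyl under basic conditions that leave the methyl acetal and the spiro ether intact.

**Step 17**
Reactants: 21 (13R)-8β-acetoxy-9α,13:15,16-diepoxy-15ξ-methoxylabdan-7-one
Product: 22 (13R)-8β-acetoxy-15ξ-hydroxy-9α,13:15,16-diepoxylabdan-7-one
Conditions: AcOH/H2O/THF (3:1:1), 40 °C
Reagents that add atoms: water, O
Why: Mild acid hydrolysis of the methyl furanoside gives the lactol, and the tertiary acetate, the ketone and the still saturated spiro ether tolerate aqueous acetic acid.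

**Step 18**
Reactants: 22 (13R)-8β-acetoxy-15ξ-hydroxy-9α,13:15,16-diepoxylabdan-7-one
Product: 24 (5S,8R,9S,10S,13R)-8-acetoxy-9,13:15,16-diepoxylabd-14-en-7-one (CNP0165143.1), via C15 mesylate 23 (not isolated)
Conditions: MsCl, Et3N, CH2Cl2, −20 °C to rt; NaHCO3 work-up, Et3N-deactivated silica
Reagents that add atoms: none
Why: Sulfonylation of the lactol and E1-type loss of methanesulfonate from the oxocarbenium ion, with Et3N removing H14 (the only β-hydrogens, C13 being quaternary), gives the cyclic enol ether as in furanoid glycal syntheses, and the base-buffered work-up protects the acid-labile allylic spiro ether.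

**Compound list**
1 | (+)-sclareolide | O=C1C[C@H]2[C@](C)(O1)CC[C@H]3C(C)(C)CCC[C@]23C | starting material
2 | methyl 13,14,15,16-tetranorlabd-8-en-12-oate | COC(=O)CC1=C(C)CC[C@H]2C(C)(C)CCC[C@]12C | intermediate
3 | methyl 7-oxo-13,14,15,16-tetranorlabd-8-en-12-oate | COC(=O)CC1=C(C)C(=O)C[C@H]2C(C)(C)CCC[C@]12C | intermediate
4 | methyl 7β-hydroxy-13,14,15,16-tetranorlabd-8-en-12-oate (7S) | COC(=O)CC1=C(C)[C@@H](O)C[C@H]2C(C)(C)CCC[C@]12C | intermediate
5 | methyl 7β-(tert-butyldimethylsilyloxy)-13,14,15,16-tetranorlabd-8-en-12-oate | COC(=O)CC1=C(C)[C@@H](O[Si](C)(C)C(C)(C)C)C[C@H]2C(C)(C)CCC[C@]12C | intermediate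
6 | 7β-(tert-butyldimethylsilyloxy)-13,14,15,16-tetranorlabd-8-en-12-ol | OCCC1=C(C)[C@@H](O[Si](C)(C)C(C)(C)C)C[C@H]2C(C)(C)CCC[C@]12C | intermediate
7 | 7β-(tert-butyldimethylsilyloxy)-13,14,15,16-tetranorlabd-8-en-12-al | O=CCC1=C(C)[C@@H](O[Si](C)(C)C(C)(C)C)C[C@H]2C(C)(C)CCC[C@]12C | intermediate
8 | methyl 4,4-dimethoxybutanoate | COC(=O)CCC(OC)OC | starting material
9 | lithium enolate of 8 (lithium 1,4,4-trimethoxybut-1-en-1-olate) | [Li]OC(OC)=CCC(OC)OC | intermediate
10 | methyl 7β-(tert-butyldimethylsilyloxy)-12-hydroxy-15,15-dimethoxylabd-8-en-16-oate (C12/C13 diastereomer mixture) | COC(=O)C(CC(OC)OC)C(O)CC1=C(C)[C@@H](O[Si](C)(C)C(C)(C)C)C[C@H]2C(C)(C)CCC[C@]12C | intermediate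
11 | C12 methanesulfonate of 10 | COC(=O)C(CC(OC)OC)C(OS(C)(=O)=O)CC1=C(C)[C@@H](O[Si](C)(C)C(C)(C)C)C[C@H]2C(C)(C)CCC[C@]12C | intermediate
12 | methyl (12E)-7β-(tert-butyldimethylsilyloxy)-15,15-dimethoxylabda-8,12-dien-16-oate | COC(=O)/C(CC(OC)OC)=C/CC1=C(C)[C@@H](O[Si](C)(C)C(C)(C)C)C[C@H]2C(C)(C)CCC[C@]12C | intermediate
13 | (12E)-7β-(tert-butyldimethylsilyloxy)-15,15-dimethoxylabda-8,12-dien-16-ol | OC/C(CC(OC)OC)=C/CC1=C(C)[C@@H](O[Si](C)(C)C(C)(C)C)C[C@H]2C(C)(C)CCC[C@]12C | intermediate
14 | (12R,13R)-12,13-epoxy-7β-(tert-butyldimethylsilyloxy)-15,15-dimethoxylabd-8-en-16-ol | OC[C@@]3(CC(OC)OC)O[C@@H]3CC1=C(C)[C@@H](O[Si](C)(C)C(C)(C)C)C[C@H]2C(C)(C)CCC[C@]12C | intermediate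
15 | (13R)-7β-(tert-butyldimethylsilyloxy)-15,15-dimethoxylabd-8-ene-13,16-diol | OC[C@](O)(CC(OC)OC)CCC1=C(C)[C@@H](O[Si](C)(C)C(C)(C)C)C[C@H]2C(C)(C)CCC[C@]12C | intermediate
16 | (13R)-7β-(tert-butyldimethylsilyloxy)-15ξ-methoxy-15,16-epoxylabd-8-en-13-ol | COC3C[C@@](O)(CO3)CCC1=C(C)[C@@H](O[Si](C)(C)C(C)(C)C)C[C@H]2C(C)(C)CCC[C@]12C | intermediate
17 | (13R)-15ξ-methoxy-15,16-epoxylabd-8-ene-7β,13-diol | COC3C[C@@](O)(CO3)CCC1=C(C)[C@@H](O)C[C@H]2C(C)(C)CCC[C@]12C | intermediate
18 | (13R)-8β,9β:15,16-diepoxy-15ξ-methoxylabdane-7β,13-diol | COC3C[C@@](O)(CO3)CC[C@@]14O[C@@]4(C)[C@@H](O)C[C@H]2C(C)(C)CCC[C@]12C | intermediate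
19 | (13R)-9α,13:15,16-diepoxy-15ξ-methoxylabdane-7β,8β-diol | O[C@@]1(C)[C@@H](O)C[C@H]2C(C)(C)CCC[C@]2(C)[C@@]12CC[C@]3(CC(OC)OC3)O2 | intermediate
20 | (13R)-8β-hydroxy-9α,13:15,16-diepoxy-15ξ-methoxylabdan-7-one | O[C@@]1(C)C(=O)C[C@H]2C(C)(C)CCC[C@]2(C)[C@@]12CC[C@]3(CC(OC)OC3)O2 | intermediate
21 | (13R)-8β-acetoxy-9α,13:15,16-diepoxy-15ξ-methoxylabdan-7-one | CC(=O)O[C@@]1(C)C(=O)C[C@H]2C(C)(C)CCC[C@]2(C)[C@@]12CC[C@]3(CC(OC)OC3)O2 | intermediate
22 | (13R)-8β-acetoxy-15ξ-hydroxy-9α,13:15,16-diepoxylabdan-7-one | CC(=O)O[C@@]1(C)C(=O)C[C@H]2C(C)(C)CCC[C@]2(C)[C@@]12CC[C@]3(CC(O)OC3)O2 | intermediate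
23 | C15 methanesulfonate of 22 | CC(=O)O[C@@]1(C)C(=O)C[C@H]2C(C)(C)CCC[C@]2(C)[C@@]12CC[C@]3(CC(OS(C)(=O)=O)OC3)O2 | intermediate
24 | (5S,8R,9S,10S,13R)-8-acetoxy-9,13:15,16-diepoxylabd-14-en-7-one (CNP0165143.1) | CC(=O)O[C@@]1(C)C(=O)C[C@H]2C(C)(C)CCC[C@]2(C)[C@@]12CC[C@]1(C=COC1)O2 | target

**Step count and risks**
Total step count: 18. Longest linear sequence: 18 steps, from 1 to 24 (8 is used as bought).

The three steps most likely to fail:

Step 14. The hydroxyl-directed delivery has to beat the steric preference of the tetrasubstituted alkene for α-face attack; an α-epoxide would lead to the 9-epi spiro ether. The fallback builds the β-epoxide by a bromohydrin ring closure that relies on trans-diaxial opening and not on direction. It sets out from 16. TESOTf and 2,6-lutidine give the 13-O-triethylsilyl ether F1, which keeps O13 out of a bromoetherification. NBS in wet THF at 0 °C puts bromine on the open α face, and water opens the bromonium ion axially at C8 to give the 9α-bromo-8β-hydroxy bromohydrin F2. K2CO3 in MeOH closes it with inversion at C9 to the bis-silylated 8β,9β-epoxide F3. Bu4NF removes both silyl groups and gives 18, where the fallback comes back to the route; 18 is cyclised with CSA as in step 14.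

Step 16. Direct acetylation of the axial tertiary 8β-hydroxyl, which is flanked by the spiro centre and 1,3-diaxial to the C10 methyl, may stall. The fallback moves the acetate in by an orthoester instead of acylating the tertiary alcohol. It sets out from 19. MeC(OMe)3 with catalytic PPTS gives the cyclic 7β,8β-(1-methoxyethylidene) orthoacetate F4. Brief treatment with cold aqueous acetic acid opens it stereoelectronically to the axial ester, the 8β-acetoxy-7β-ol F5. Immediate buffered oxidation (Dess–Martin periodinane, NaHCO3), before any acyl migration, gives 21, where the fallback comes back to the route.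

Step 18. The lactol can open to a β-alkoxy aldehyde, and the product ionises to the furan with traces of acid. The fallback skips the lactol and its sulfonate. It sets out from 21 and treats the methyl acetal with TMSOTf and iPr2NEt in CH2Cl2 at −20 °C (Gassman-type conversion of an acetal into an enol ether, quenched with Et3N), which gives 24 directly, where it comes back to the route. It makes no new compound (none F0).

**Further compounds**
F1 | step 14 | (13R)-7β-(tert-butyldimethylsilyloxy)-13-(triethylsilyloxy)-15ξ-methoxy-15,16-epoxylabd-8-ene | COC3C[C@@](O[Si](CC)(CC)CC)(CO3)CCC1=C(C)[C@@H](O[Si](C)(C)C(C)(C)C)C[C@H]2C(C)(C)CCC[C@]12C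
F2 | step 14 | (13R)-9α-bromo-7β-(tert-butyldimethylsilyloxy)-13-(triethylsilyloxy)-15ξ-methoxy-15,16-epoxylabdan-8β-ol | O[C@@]1(C)[C@@H](O[Si](C)(C)C(C)(C)C)C[C@H]2C(C)(C)CCC[C@]2(C)[C@@]1(Br)CC[C@]3(CC(OC)OC3)O[Si](CC)(CC)CC
F3 | step 14 | (13R)-8β,9β:15,16-diepoxy-7β-(tert-butyldimethylsilyloxy)-13-(triethylsilyloxy)-15ξ-methoxylabdane | COC3C[C@@](O[Si](CC)(CC)CC)(CO3)CC[C@@]14O[C@@]4(C)[C@@H](O[Si](C)(C)C(C)(C)C)C[C@H]2C(C)(C)CCC[C@]12C
F4 | step 16 | (13R)-9α,13:15,16-diepoxy-15ξ-methoxy-7β,8β-(1-methoxyethylidenedioxy)labdane | COC4(C)O[C@@]1(C)[C@@H](O4)C[C@H]2C(C)(C)CCC[C@]2(C)[C@@]12CC[C@]3(CC(OC)OC3)O2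
F5 | step 16 | (13R)-8β-acetoxy-9α,13:15,16-diepoxy-15ξ-methoxylabdan-7β-ol | CC(=O)O[C@@]1(C)[C@@H](O)C[C@H]2C(C)(C)CCC[C@]2(C)[C@@]12CC[C@]3(CC(OC)OC3)O2
F0 | step 18 | none | none
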